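**Numbering.** Germacrane numbering is used for all ring compounds: ring carbons C1–C10, methyl C14 on C10, methyl C15 on C4, isopropyl C11–C13 on C7. In the cyclohexenol 9 the carbinol carbon is germacrane C6, the ring alkene is C5=C4 and the isopropenyl-bearing carbon is C1.

**Route in outline.** 1 → 2; 3 + 4 → 5; 5 + 2 → (6, 7, 8) → 9; 9 → (10, 11) → 12 → 13 → (14) → 15 → 16 → 17 → 18 → 19; 20 → (21) → 22; 19 + 22 → 23 → (24) → 25. Numbers in brackets are not isolated.

## Analysis of the target

The target 25 is a germacrane: a ten-membered carbocycle with an E-trisubstituted alkene C1=C10, a trans-4,5-epoxide, a 4-hydroxybenzoate on O6, an isopropyl group on C7 and a free hydroxyl on C8. Five contiguous stereocentres run from C4 to C8 (4R,5R,6S,7R,8R). The epoxide is the one an E-4,5-alkene gives when oxygen enters from the face on which O6 stands; O6 and the isopropyl group lie on opposite faces of the ring, O8 and the isopropyl group on the same face, so O6 and O8 are 1,3-anti. The epoxide sits across the ring from C1=C10, so acid can trigger transannular cyclisation. Any 1(10)E,4E-diene on the way is a 1,5-diene that can undergo Cope rearrangement on heating. The aryl ester is 1,3 to a free secondary hydroxyl and can shift or be cleaved by base or peroxide. The hard parts are closing a ten-membered ring that holds an E-alkene, placing five neighbouring centres on a flexible ring, and telling two secondary hydroxyls apart. The strategy rests on the atoms C6(O)–C7–C8–C9–C10=C1, which form the 5-enone pattern left by an oxy-Cope rearrangement. Joining C1 to C6 and cutting C8–C9 returns a six-membered ring C1–C6 with C15 on C4 and the three-carbon unit C10/C9/C14 on C1, which is a p-menthane.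

## Retrosynthetic reasoning

**C8–O to C8–Si (25 ⇒ 23).** The C8 hydroxyl is traced to a carbon–silicon bond that is oxidised with retention in the last step, together with removal of the phenol silyl ether. Silicon is chosen because it makes O6 the only free oxygen when the ester is put on, and because a silyl group at C8 is not expelled from a C6 enolate earlier in the route. The silyl group is benzyldimethylsilyl, since its oxidation needs only fluoride and basic peroxide, which the alkene and the epoxide tolerate.

**Ester C–O bond (23 ⇒ 19 + 22).** The acyl–O6 bond is cut to give the epoxy alcohol 19 and the silyl-protected acid 22, made from 20. The forward step must be neutral because of the epoxide.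

**Epoxide C–O bonds (19 ⇒ 18).** Both epoxide bonds are removed to give the E-allylic alcohol 18. The C6 hydroxyl then directs the oxidant to C4=C5 and away from C1=C10, and its configuration fixes the face of attack.

**C6–H bond (18 ⇒ 17 ⇒ 16 ⇒ 15).** The carbinol is traced to the ketone 15. Hydride is expected to enter from the ring periphery and give the C6 epimer 16, so an inversion through the ester 17 is built into the plan.

**Alkene geometry (15 ⇒ 13 ⇒ 12).** The 4E-enone is traced to the 4Z-enone 12 through the C4 selenide 13. The key step below can only give the Z geometry, because C4=C5 is the alkene of the starting six-membered ring. Addition and syn-elimination turn it under kinetic control.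

**C8–C9 cut, C1–C6 joined (12 ⇒ 9).** This is the key disconnection. The [3,3] shift in reverse breaks C8–C9 and remakes C1–C6, which contracts the ten-membered ring to the cyclohexenol 9. One step then gives the ring, the E-alkene C1=C10 and the C8 centre, without end-to-end cyclisation, from a precursor with two stereocentres.

**C6–C7 bond (9 ⇒ 2 + 8).** The carbinol–alkenyl bond is cut to give the enone 2 and the vinyllithium 8. Compound 8 comes from the hydrazone 5 (from 3 and 4) by dianion silylation and a Shapiro reaction, which places silicon trans to lithium. Compound 2 comes from 1 by allylic oxidation and carries the only stereocentre taken from the chiral pool.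

## Alternatives that were turned down

**Alternative 1:** The C4–C5 bond is cut, leading from diol A2 back to the open-chain keto aldehyde A1. In the forward step SmI2 reduces the carbonyl groups to ketyls; their coupling forms C4–C5 with both carbinol centres and closes the ten-membered ring. Sulfonylation of the secondary C5 hydroxyl and closure by the tertiary alkoxide, with inversion at C5, would then give the epoxide.
- For it: the oxygen atoms of the epoxide carbons are made where they are needed, and C1=C10 is set in the open chain by ordinary olefination. There is no Z-to-E correction at C4–C5; on this point it is stronger than the chosen route.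
- Against it: A1 needs the C6–C8 triad built linearly, about a dozen steps. Its C6 ether is α to the aldehyde, and a ketyl or organosamarium at C5 can expel it. End-to-end closure of a ten-membered ring calls for high dilution. Nothing in the chain controls the faces at the two new centres.
- Comparison: the chosen route forms the ring by bond cleavage at normal concentration and draws C1=C10 and C8 from one chiral-pool centre.

**Alternative 2:** The C6–C7 bond is cut, leading from A4 back to the thirteen-membered diallylic ether A3. In the forward step lithiation at C6 starts a [2,3] shift that forms C6–C7, breaks O–C12, makes the isopropenyl group and contracts the ring to the ten-membered triene A4.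
- For it: one concerted step sets C6 and C7 and gives a free C6 hydroxyl on a 4E-diene, ready for directed epoxidation. It is stronger than the chosen route on C6 and on the 4E geometry, which cost the chosen route five steps.
- Against it: A3 needs a macro-etherification under dilution and a separate construction of C8. It has two allylic C–O positions (C6 and C12) that can be lithiated, and a [1,2] shift competes. The stereochemical course depends on the conformation of a thirteen-membered ring. The isopropenyl group must later be hydrogenated beside two ring alkenes, for example with RhCl(PPh3)3.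
- Comparison: the chosen route reaches its ring precursor in three steps from 1 with the stereochemical course fixed by a chair.

**Alternative 3:** The C9–C10 bond is cut, leading from the silyl-protected target A6 back to the alkynyl bis-epoxide A5. In the forward step zerovalent nickel (Ni(cod)2 with PBu3) couples the alkyne with the terminal epoxide, with Et3B as reductant. C9–C10 forms, hydrogen goes to C1 syn, O8 is set free and the ring closes.
- For it: the last C–C bond gives the ring, the E-alkene and the free C8 hydroxyl at once, with all stereocentres set in the open chain. Its end-game is far shorter than that of the chosen route, which needs nine steps after the ring is formed.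
- Against it: A5 holds a second, trisubstituted epoxide that must survive the borane and the low-valent metal. A dialkyl alkyne offers little regiochemical bias, and bond formation at C1 would give a nine-membered ring with an exocyclic alkene. A ten-membered ring with an E-trisubstituted alkene formed through a metallacycle is strained. The linear synthesis of A5 with five stereocentres is long.
- Comparison: the chosen route offers a ring-forming reaction with a predictable chair transition state on a short precursor.

Key step: step 4

## Route

Assumption: compounds 15–18 adopt the crossed conformation usual for germacra-1(10)E,4E-dienes (C14 and C15 on one face, the sp2 planes roughly perpendicular to the mean ring plane), so reagents reach C4, C5 and C6 from the ring periphery.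

Step 1
Reactants: 1 (S)-(−)-limonene
Product: 2 (R)-isopiperitenone
Conditions: Cr(CO)6 (cat.), t-BuOOH, MeCN, reflux
Reagents that add atoms: tert-butyl hydroperoxide, CC(C)(C)OO
Why: Chromium-catalysed allylic oxidation of a cyclohexene methylene to the enone; oxidation at C3 gives 2, oxidation at C6 gives carvone as an expected co-product that is removed by chromatography; the stereocentre is not involved, and the neutral medium should keep the α-centre of 2 from epimerising or drifting to the isopropylidene isomer.

Step 2
Reactants: 3 3-methylbutan-2-one; 4 2,4,6-triisopropylbenzenesulfonohydrazide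
Product: 5 (E)-N'-(3-methylbutan-2-ylidene)-2,4,6-triisopropylbenzenesulfonohydrazide
Conditions: MeOH, HCl (cat.), rt
Reagents that add atoms: none
Why: Acid-catalysed condensation of a ketone with an arenesulfonyl hydrazide; the N–N bond settles anti to the isopropyl group, which directs the later syn deprotonation to the methyl group.

Step 3
Reactants: 5 trisylhydrazone of 3-methylbutan-2-one; 2 (R)-isopiperitenone
Product: 9 (1R,6R)-1-[(1E)-1-(benzyldimethylsilyl)-3-methylbut-1-en-2-yl]-3-methyl-6-(prop-1-en-2-yl)cyclohex-2-en-1-ol, via hydrazone dianion 6 (not isolated), via N-lithio silyl hydrazone 7 (not isolated), via vinyllithium 8 (not isolated)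
Conditions: n-BuLi (2 equiv), THF, −78 °C; BnMe2SiCl, −78 °C; n-BuLi (1 equiv), −78 to 0 °C; then 2, −78 °C; NH4Cl aq.
Reagents that add atoms: benzylchlorodimethylsilane, C[Si](C)(Cl)Cc1ccccc1
Why: Shapiro reaction in its tandem form (dianion, trapping at carbon, second syn deprotonation, loss of sulfinate and N2) followed by 1,2-addition of a vinyllithium to an enone; silylation occurs at the syn carbon of 6, the hydrazone geometry is kept at low temperature so the third equivalent of base removes a CH2Si proton of 7, and the syn-dianion places the carbanion substituent away from nitrogen, which should give 8 with lithium trans to silicon; 8 adds to the carbonyl of 2 from the face opposite the isopropenyl group (equatorial attack on the half-chair), which sets the carbinol centre as R and the two alkenyl groups trans.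

Step 4
Reactants: 9 dialkenyl cyclohexenol
Product: 12 (1(10)E,4Z,7S,8R)-8-(benzyldimethylsilyl)germacra-1(10),4-dien-6-one, via potassium alkoxide 10 (not isolated), via potassium enolate 11 (not isolated)
Conditions: KH, 18-crown-6, THF, 0 °C to rt; AcOH, −78 °C
Reagents that add atoms: none
Why: Anionic oxy-Cope rearrangement: KH with 18-crown-6 gives the dissociated alkoxide 10, whose [3,3] shift through C8=C7–C6–C1–C10=C9 forms C8–C9 and breaks C1–C6; the closest known reaction type is the ring expansion of trans-1,2-dialkenylcyclohexanols and 2-isopropenyl-1-alkenylcyclohex-2-enols to cyclodec-5-enones. The ten-membered ring is not closed end to end but appears by four-atom ring expansion as the bond shared by the six-membered ring and the chair array breaks, and formation of enolate 11 makes the step irreversible. With the alkenyl groups trans, only the chair with the ring bonds C6–C5 and C1–C2 equatorial is open; the equatorial C1–C2 bond ends up trans to C9 across the new C1=C10 bond (E), while C4=C5 of the old ring stays Z. The E-vinylsilane puts silicon equatorial on the chair, so C8–C9 forms on the face fixed by C1 and C6 and C8 should be R by chirality transfer. C7 is created when 11 is protonated: C9 closes the inner face and silicon points away from the enolate plane, so acetic acid should reach C7 from the outer face beside H8 and give 7S, and this centre stays open to base equilibration. The step needs chair over boat and [3,3] over [1,3], and the trans-diequatorial alkenyl groups and the equatorial silyl group secure the chair. Silicon stands at C8 because an alkoxy group there would be expelled from the enolate, and its position trans to C6 keeps it out of reach of the alkoxide, so silyl migration to oxygen should not compete.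

Step 5
Reactants: 12 4Z-enone
Product: 13 (1(10)E,7S,8R)-8-(benzyldimethylsilyl)-4-(phenylselanyl)germacr-1(10)-en-6-one (C4 epimers)
Conditions: (PhSe)2, NaBH4, EtOH, rt; then 12, AcOH, THF, 0 °C to rt
Reagents that add atoms: diphenyl diselenide, c1ccc(cc1)[Se][Se]c1ccccc1
Why: Conjugate (Michael) addition of a selenolate to an enone under buffered conditions; the soft nucleophile adds to C4 of the Z-enone and acetic acid traps the enolate, which limits retro-addition; the configuration at C4 does not matter because the centre is removed in step 6, and C7 and C8 are not touched.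

Step 6
Reactants: 13 C4 selenide
Product: 15 (1(10)E,4E,7S,8R)-8-(benzyldimethylsilyl)germacra-1(10),4-dien-6-one, via selenoxide 14 (not isolated)
Conditions: mCPBA (1.0 equiv), CH2Cl2, −78 °C; i-Pr2NH, −78 to 0 °C
Reagents that add atoms: none
Why: Selenide oxidation and selenoxide syn-elimination; the acidified C5–H bonds α to the ketone should be taken in preference to those at C3 and C15, and of the two C5 hydrogens the one whose loss leaves the ring bonds C3–C4 and C5–C6 anticlinal is favoured, since the other needs these bonds eclipsed in a ten-membered ring, so the E-enone should form under kinetic control as is usual for syn-eliminations in ten-membered rings; the amine traps PhSeOH, and 15 is kept at or below room temperature because it is a 1,5-diene that can undergo Cope rearrangement.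

Step 7
Reactants: 15 4E-enone
Product: 16 (1(10)E,4E,6S,7S,8R)-8-(benzyldimethylsilyl)germacra-1(10),4-dien-6-ol
Conditions: i-Bu2AlH, CH2Cl2, −78 °C; aq. potassium sodium tartrate
Reagents that add atoms: none
Why: 1,2-Reduction of an enone with a hindered aluminium hydride; in the crossed conformation hydride can reach C6 only from the ring periphery, anti to the C7–C8 bond and away from the C15 methyl group (Felkin–Anh sense), which should give the 6S alcohol, the epimer of the one needed; this is accepted and corrected in step 8.

Step 8
Reactants: 16 6S-dienol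
Product: 17 (1(10)E,4E,6R,7S,8R)-8-(benzyldimethylsilyl)germacra-1(10),4-dien-6-yl 4-nitrobenzoate
Conditions: 4-O2NC6H4CO2H, PPh3, DIAD, THF, 0 °C to rt
Reagents that add atoms: 4-nitrobenzoic acid, OC(=O)c1ccc(cc1)[N+](=O)[O-]
Why: Mitsunobu inversion of a secondary allylic alcohol; the activated oxygen of 16 lies near the alkene plane and the carboxylate enters C6 from the open outer face, so SN2 inversion to the 6R ester is expected; the acidic 4-nitrobenzoic acid is the usual choice for hindered alcohols.

Step 9
Reactants: 17 4-nitrobenzoate
Product: 18 (1(10)E,4E,6R,7S,8R)-8-(benzyldimethylsilyl)germacra-1(10),4-dien-6-ol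
Conditions: K2CO3, MeOH, rt
Reagents that add atoms: none
Why: Base-catalysed methanolysis of an activated aryl ester; no stereocentre is touched and C7 is no longer epimerisable.

Step 10
Reactants: 18 6R-dienol
Product: 19 (1(10)E,4R,5R,6S,7S,8R)-8-(benzyldimethylsilyl)-4,5-epoxygermacr-1(10)-en-6-ol
Conditions: VO(acac)2 (cat.), t-BuOOH, CH2Cl2, 0 °C
Reagents that add atoms: tert-butyl hydroperoxide, CC(C)(C)OO
Why: Hydroxyl-directed epoxidation of an allylic alcohol; the vanadium-bound peroxide reacts only with C4=C5 and leaves C1=C10 alone; with H6 eclipsing the alkene to avoid allylic 1,3-strain with C15, the hydroxyl lies on the outer face and delivers oxygen there, which should give the threo 4R,5R epoxide.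

Step 11
Reactants: 20 4-hydroxybenzoic acid
Product: 22 4-(tert-butyldimethylsilyloxy)benzoic acid, via bis-silylated acid 21 (not isolated)
Conditions: TBSCl, imidazole, DMF, rt; then AcOH/THF/H2O, rt
Reagents that add atoms: tert-butyldimethylsilyl chloride, CC(C)(C)[Si](C)(C)Cl
Why: Silylation of phenol and acid followed by selective hydrolysis of the labile silyl ester; standard protecting-group chemistry with no stereocentre involved.

Step 12
Reactants: 19 epoxy alcohol; 22 silyl-protected acid
Product: 23 (1(10)E,4R,5R,6S,7S,8R)-8-(benzyldimethylsilyl)-4,5-epoxygermacr-1(10)-en-6-yl 4-(tert-butyldimethylsilyloxy)benzoate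
Conditions: DCC, DMAP (cat.), CH2Cl2, 0 °C to rt
Reagents that add atoms: none
Why: Steglich esterification; O6 is the only free oxygen because C8 still carries silicon, so the two oxygen functions are told apart without further protection, and the neutral conditions spare the epoxide.

Step 13
Reactants: 23 silyl ester
Product: 25 (1(10)E,4R,5R,6S,7R,8R)-4,5-epoxy-8-hydroxygermacr-1(10)-en-6-yl 4-hydroxybenzoate (CNP0319712.1), via fluorosilane phenol 24 (not isolated)
Conditions: Bu4NF, THF, 0 °C to rt; then KHCO3, 30% H2O2, MeOH/THF, rt
Reagents that add atoms: hydrogen peroxide, OO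
Why: Tamao–Fleming oxidation of a benzyldimethylsilyl group; fluoride cleaves the benzyl–silicon bond and the aryl silyl ether, and 24 is oxidised by basic peroxide with migration of C8 from silicon to oxygen with retention, which should give 8R; no acid or electrophile is used, so alkene and epoxide should survive, and the phenoxide form of the ester lowers its reactivity toward peroxide.

## Compound list

1 | (S)-(−)-limonene | CC1=CC[C@H](CC1)C(C)=C | starting material
2 | (R)-isopiperitenone, (6R)-3-methyl-6-(prop-1-en-2-yl)cyclohex-2-en-1-one | CC1=CC(=O)[C@H](CC1)C(C)=C | intermediate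
3 | 3-methylbutan-2-one | CC(C)C(C)=O | starting material
4 | 2,4,6-triisopropylbenzenesulfonohydrazide | CC(C)c1cc(C(C)C)c(c(c1)C(C)C)S(=O)(=O)NN | starting material
5 | (E)-N'-(3-methylbutan-2-ylidene)-2,4,6-triisopropylbenzenesulfonohydrazide | CC(C)/C(C)=N/NS(=O)(=O)c1c(cc(cc1C(C)C)C(C)C)C(C)C | intermediate
6 | C,N-dilithio dianion of 5 (lithiated at the methyl group) | CC(C)/C(C[Li])=N/N([Li])S(=O)(=O)c1c(cc(cc1C(C)C)C(C)C)C(C)C | intermediate
7 | N-lithio trisylhydrazone of 1-(benzyldimethylsilyl)-3-methylbutan-2-one (N–N syn to CH2Si) | CC(C)/C(C[Si](C)(C)Cc1ccccc1)=N/N([Li])S(=O)(=O)c1c(cc(cc1C(C)C)C(C)C)C(C)C | intermediate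
8 | [(1Z)-1-(benzyldimethylsilyl)-3-methylbut-1-en-2-yl]lithium (lithium trans to silicon) | CC(C)/C([Li])=C\[Si](C)(C)Cc1ccccc1 | intermediate
9 | (1R,6R)-1-[(1E)-1-(benzyldimethylsilyl)-3-methylbut-1-en-2-yl]-3-methyl-6-(prop-1-en-2-yl)cyclohex-2-en-1-ol | CC(C)/C(=C\[Si](C)(C)Cc1ccccc1)[C@@]2(O)C=C(C)CC[C@@H]2C(C)=C | intermediate
10 | potassium alkoxide of 9 | CC(C)/C(=C\[Si](C)(C)Cc1ccccc1)[C@@]2([O-])C=C(C)CC[C@@H]2C(C)=C.[K+] | intermediate
11 | potassium C6=C7 enolate of 12 (O cis to C8) | C/C1=C\CC/C(C)=C\C(\[O-])=C(C(C)C)\[C@H]([Si](C)(C)Cc2ccccc2)C1.[K+] | intermediate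
12 | (1(10)E,4Z,7S,8R)-8-(benzyldimethylsilyl)germacra-1(10),4-dien-6-one | C/C1=C\CC/C(C)=C\C(=O)[C@H](C(C)C)[C@H]([Si](C)(C)Cc2ccccc2)C1 | intermediate
13 | (1(10)E,7S,8R)-8-(benzyldimethylsilyl)-4-(phenylselanyl)germacr-1(10)-en-6-one, C4 epimers | C/C1=C\CCC(C)([Se]c2ccccc2)CC(=O)[C@H](C(C)C)[C@H]([Si](C)(C)Cc2ccccc2)C1 | intermediate
14 | selenoxide of 13 | C/C1=C\CCC(C)([Se](=O)c2ccccc2)CC(=O)[C@H](C(C)C)[C@H]([Si](C)(C)Cc2ccccc2)C1 | intermediate
15 | (1(10)E,4E,7S,8R)-8-(benzyldimethylsilyl)germacra-1(10),4-dien-6-one | C/C1=C\CC/C(C)=C/C(=O)[C@H](C(C)C)[C@H]([Si](C)(C)Cc2ccccc2)C1 | intermediate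
16 | (1(10)E,4E,6S,7S,8R)-8-(benzyldimethylsilyl)germacra-1(10),4-dien-6-ol | C/C1=C\CC/C(C)=C/[C@H](O)[C@H](C(C)C)[C@H]([Si](C)(C)Cc2ccccc2)C1 | intermediate
17 | (1(10)E,4E,6R,7S,8R)-8-(benzyldimethylsilyl)germacra-1(10),4-dien-6-yl 4-nitrobenzoate | C/C1=C\CC/C(C)=C/[C@@H](OC(=O)c2ccc(cc2)[N+](=O)[O-])[C@H](C(C)C)[C@H]([Si](C)(C)Cc2ccccc2)C1 | intermediate
18 | (1(10)E,4E,6R,7S,8R)-8-(benzyldimethylsilyl)germacra-1(10),4-dien-6-ol | C/C1=C\CC/C(C)=C/[C@@H](O)[C@H](C(C)C)[C@H]([Si](C)(C)Cc2ccccc2)C1 | intermediate
19 | (1(10)E,4R,5R,6S,7S,8R)-8-(benzyldimethylsilyl)-4,5-epoxygermacr-1(10)-en-6-ol | C/C1=C\CC[C@@]2(C)O[C@@H]2[C@@H](O)[C@H](C(C)C)[C@H]([Si](C)(C)Cc2ccccc2)C1 | intermediate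
20 | 4-hydroxybenzoic acid | O=C(O)c1ccc(O)cc1 | starting material
21 | tert-butyldimethylsilyl 4-(tert-butyldimethylsilyloxy)benzoate | CC(C)(C)[Si](C)(C)Oc1ccc(cc1)C(=O)O[Si](C)(C)C(C)(C)C | intermediate
22 | 4-(tert-butyldimethylsilyloxy)benzoic acid | CC(C)(C)[Si](C)(C)Oc1ccc(cc1)C(=O)O | intermediate
23 | (1(10)E,4R,5R,6S,7S,8R)-8-(benzyldimethylsilyl)-4,5-epoxygermacr-1(10)-en-6-yl 4-(tert-butyldimethylsilyloxy)benzoate | C/C1=C\CC[C@@]2(C)O[C@@H]2[C@@H](OC(=O)c2ccc(O[Si](C)(C)C(C)(C)C)cc2)[C@H](C(C)C)[C@H]([Si](C)(C)Cc2ccccc2)C1 | intermediate
24 | (1(10)E,4R,5R,6S,7S,8R)-4,5-epoxy-8-(fluorodimethylsilyl)germacr-1(10)-en-6-yl 4-hydroxybenzoate | C/C1=C\CC[C@@]2(C)O[C@@H]2[C@@H](OC(=O)c2ccc(O)cc2)[C@H](C(C)C)[C@H]([Si](C)(C)F)C1 | intermediate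
25 | (1(10)E,4R,5R,6S,7R,8R)-4,5-epoxy-8-hydroxygermacr-1(10)-en-6-yl 4-hydroxybenzoate | C/C1=C\CC[C@@]2(C)O[C@@H]2[C@@H](OC(=O)c2ccc(O)cc2)[C@H](C(C)C)[C@H](O)C1 | target

## Step count and least certain steps

Total: 13 steps. Longest linear sequence: 11 steps (1, 3–10, 12, 13).

**Step 4 (key step).** Three processes may spoil it.
- Leakage through the boat transition state or a [1,3] shift, because the silyl group crowds the forming C8–C9 bond; this would erode the configuration at C8 or the E geometry of C1=C10.
- Attack of the dissociated alkoxide or enolate on silicon with loss of the benzyl group.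
- Protonation of C7 from the wrong face; this would be met by base equilibration at the ketone stage.

Fallback: the neutral thermal variant. From 9, silylation of the tertiary hydroxyl gives the trimethylsilyl ether F1. Heating F1 in toluene in a sealed tube drives the same chair [3,3] shift without any anion and gives the silyl enol ether F2. Methanolysis with K2CO3 in MeOH returns to the route at 12.

**Step 3.** The geometry of 8 may be lost if the syn-dianion does not hold the bulky silyl group away from nitrogen, and silylation at nitrogen may compete with silylation at carbon. A Z-vinylsilane would place silicon axial in step 4 and within reach of the alkoxide.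

Fallback: geometry fixed by a chelate. Benzyl(ethynyl)dimethylsilane F3, made from ethynylmagnesium bromide and benzylchlorodimethylsilane, is lithiated and added to 2 to give the propargylic alcohol F4. Hydroxyl-directed anti-carbomagnesiation with i-PrMgCl and CuI (cat.) places isopropyl on the carbon next to the carbinol and magnesium, chelated to the alkoxide, on the silyl-bearing carbon. Protonation returns to the route at 9. The facial selectivity of the small acetylide on 2 is less secure than that of 8.

**Step 6.** Elimination may run toward C3 or C15, or may give back the Z-enone, and the strained E-enone may re-equilibrate to 12 by reversible addition of selenium species.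

Fallback: stereospecific inversion at the alcohol stage. From 12, reduction with i-Bu2AlH gives the Z-dienols F5 (C6 epimers). Directed epoxidation with VO(acac)2 and t-BuOOH gives the cis-epoxy alcohols F6. LiPPh2 opens the epoxide at C5 with inversion to give the hydroxy phosphines F7. Methylation with MeI and syn loss of the phosphine oxide gives the E-dienols, a mixture of 16 and 18. Oxidation of this mixture with MnO2 returns to the route at 15.

**Step 7.** Facial selectivity may be poor or reversed if the ring does not adopt the assumed conformation. This is not fatal: 18 formed directly is carried on to step 10, and only 16 goes through steps 8 and 9. Step 8 itself may suffer ionisation of the allylic system.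

Fallback: reagent control. From 15, Corey–Bakshi–Shibata reduction with the oxazaborolidine enantiomer chosen to deliver hydride to the inner face, with catecholborane at low temperature, aims directly at 18 and skips steps 8 and 9 (no new compound, F0).

**Step 13.** Peroxide or fluoride may cleave the aryl ester, or the acyl group may shift from O6 to the newly freed O8.

Fallback: oxidise silicon before the ester is present. From 19, treatment with Bu4NF and then H2O2/KHCO3 gives the epoxy diol F8. The less hindered C8 hydroxyl is silylated with Et3SiCl and imidazole to give the 8-O-triethylsilyl ether F9. Esterification of O6 with 22 (DCC, DMAP) gives the ester F10. Bu4NF removes both silyl ethers and returns to the route at 25.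

## Further compounds

F1 | step 4 | trimethylsilyl ether of 9 | CC(C)/C(=C\[Si](C)(C)Cc1ccccc1)[C@@]2(O[Si](C)(C)C)C=C(C)CC[C@@H]2C(C)=C
F2 | step 4 | trimethylsilyl enol ether of 12 (C6=C7) | C/C1=C\CC/C(C)=C\C(\O[Si](C)(C)C)=C(C(C)C)\[C@H]([Si](C)(C)Cc2ccccc2)C1
F3 | step 3 | benzyl(ethynyl)dimethylsilane | C#C[Si](C)(C)Cc1ccccc1
F4 | step 3 | (1R,6R)-1-[(benzyldimethylsilyl)ethynyl]-3-methyl-6-(prop-1-en-2-yl)cyclohex-2-en-1-ol | C[Si](C)(Cc1ccccc1)C#C[C@@]2(O)C=C(C)CC[C@@H]2C(C)=C
F5 | step 6 | (1(10)E,4Z,7S,8R)-8-(benzyldimethylsilyl)germacra-1(10),4-dien-6-ol, C6 epimers | C/C1=C\CC/C(C)=C\C(O)[C@H](C(C)C)[C@H]([Si](C)(C)Cc2ccccc2)C1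
F6 | step 6 | (1(10)E,7S,8R)-8-(benzyldimethylsilyl)-4,5-cis-epoxygermacr-1(10)-en-6-ol, epoxide syn to hydroxyl, C6 epimers | C/C1=C\CCC2(C)OC2C(O)[C@H](C(C)C)[C@H]([Si](C)(C)Cc2ccccc2)C1
F7 | step 6 | (1(10)E,7S,8R)-8-(benzyldimethylsilyl)-5-(diphenylphosphanyl)germacr-1(10)-ene-4,6-diol, diastereomers | C/C1=C\CCC(C)(O)C(P(c2ccccc2)c2ccccc2)C(O)[C@H](C(C)C)[C@H]([Si](C)(C)Cc2ccccc2)C1
F0 | step 7 | none | none
F8 | step 13 | (1(10)E,4R,5R,6S,7R,8R)-4,5-epoxygermacr-1(10)-ene-6,8-diol | C/C1=C\CC[C@@]2(C)O[C@@H]2[C@@H](O)[C@H](C(C)C)[C@H](O)C1
F9 | step 13 | 8-O-triethylsilyl ether of F8 | C/C1=C\CC[C@@]2(C)O[C@@H]2[C@@H](O)[C@H](C(C)C)[C@H](O[Si](CC)(CC)CC)C1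
F10 | step 13 | 6-O-[4-(tert-butyldimethylsilyloxy)benzoate] of F9 | C/C1=C\CC[C@@]2(C)O[C@@H]2[C@@H](OC(=O)c2ccc(O[Si](C)(C)C(C)(C)C)cc2)[C@H](C(C)C)[C@H](O[Si](CC)(CC)CC)C1
A1 | alternative 1 | open-chain keto aldehyde, C6 PMB ether, C8 TBS ether | O=C[C@@H](OCc1ccc(OC)cc1)[C@H](C(C)C)[C@H](O[Si](C)(C)C(C)(C)C)C/C(C)=C/CCC(C)=O
A2 | alternative 1 | germacr-1(10)E-ene-4,5-diol, C6 PMB ether, C8 TBS ether | C/C1=C\CC[C@@](C)(O)[C@@H](O)[C@@H](OCc2ccc(OC)cc2)[C@H](C(C)C)[C@H](O[Si](C)(C)C(C)(C)C)C1
A3 | alternative 2 | thirteen-membered diallylic ether (O bridging C6 and C12), C8 TBS ether | C/C1=C\CC/C(C)=C/COC/C(C)=C/[C@H](O[Si](C)(C)C(C)(C)C)C1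
A4 | alternative 2 | germacra-1(10)E,4E,11-triene-6,8-diol 8-TBS ether | C/C1=C\CC/C(C)=C/[C@@H](O)[C@H](C(C)=C)[C@H](O[Si](C)(C)C(C)(C)C)C1
A5 | alternative 3 | open-chain alkynyl bis-epoxide with the silyl-protected ester on O6 | CC#CCC[C@@]1(C)O[C@@H]1[C@@H](OC(=O)c1ccc(O[Si](C)(C)C(C)(C)C)cc1)[C@H](C(C)C)[C@H]1CO1
A6 | alternative 3 | phenol-silylated target | C/C1=C\CC[C@@]2(C)O[C@@H]2[C@@H](OC(=O)c2ccc(O[Si](C)(C)C(C)(C)C)cc2)[C@H](C(C)C)[C@H](O)C1
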